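The naphthazarin core is cut across C1–C8a and C4–C4a. C4a and C8a are neighbouring carbons of the benzenoid ring (C4a, C5–C8, C8a), and the oxygens flanking them at C5 and C8 are identical, so this ring is a symmetric 3,6-dioxygenated benzyne. C1–C4 with the C2 side chain are a 3-substituted furan. One aryne–furan [4+2] cycloaddition closes the quinone-ring carbocycle; the furan oxygen becomes a quinone oxygen after bridge opening and para-oxidation. The precursors are the bis(methoxymethyl) ether of bromohydroquinone and the silyl ether of an (R)-3-furyl carbinol that already carries the complete 4-methylpent-3-enyl chain and the only stereocentre.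

Key step: step 5

Assumption: the B-allyl borane of the (−)-α-pinene series adds to the Re face of aryl aldehydes (its antipode is the one that gives (S)-1-phenylbut-3-en-1-ol). The sense is to be confirmed on 5 by Mosher ester analysis, and the antipodal reagent would be used if it proved opposite.

Remark: the target is drawn with the side chain on the quinoid ring; the hydroxyquinone tautomers of the 5,8-dihydroxy-1,4-naphthoquinone core interconvert rapidly, so no step has to distinguish them.

**Route**

Step 1
Reactants: 1 2-bromobenzene-1,4-diol
Product: 2 2-bromo-1,4-bis(methoxymethoxy)benzene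
Conditions: NaH, MOMCl, DMF, 0 °C → rt
Reagents that add atoms: chloromethyl methyl ether (MOMCl), COCCl
Why: Williamson-type O-alkylation of both phenoxides by the reactive α-chloro ether should give the bis-acetal, whose OCH2OCH3 groups withstand strong base and later direct the lithiation.

Step 2
Reactants: 3 furan-3-carbaldehyde
Product: 5 (1R)-1-(furan-3-yl)but-3-en-1-ol, via bis(isopinocampheyl)borinate ester 4 (not isolated)
Conditions: (+)-Ipc2BOMe [(−)-α-pinene series], allylMgBr, Et2O, 0 °C → rt; then 3, −78 °C; then NaOH (3 M aq), H2O2 (30%), rt
Reagents that add atoms: allylmagnesium bromide, C=CC[Mg]Br (its allyl group is passed on through the B-allyl borane made in the flask)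
Why: Brown asymmetric allylboration, in which allyl is transferred within a six-membered chair transition state and the isopinocampheyl groups of the (−)-α-pinene series leave the Re face of the aldehyde open, so that C1′ is set as R before the oxidative work-up cleaves borinate 4.

Step 3
Reactants: 5 (1R)-1-(furan-3-yl)but-3-en-1-ol
Product: 6 tert-butyl{[(1R)-1-(furan-3-yl)but-3-en-1-yl]oxy}dimethylsilane
Conditions: TBSCl, imidazole, DMF, rt
Reagents that add atoms: tert-butyldimethylsilyl chloride (TBSCl), CC(C)(C)[Si](C)(C)Cl
Why: Imidazole-promoted silylation of a secondary alcohol forms only an O–Si bond, so C1′ is untouched, and the ether blocks alkoxide formation and O-arylation in step 5.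

Step 4
Reactants: 6 tert-butyl{[(1R)-1-(furan-3-yl)but-3-en-1-yl]oxy}dimethylsilane; 7 2-methylbut-2-ene
Product: 8 tert-butyl{[(1R)-1-(furan-3-yl)-4-methylpent-3-en-1-yl]oxy}dimethylsilane
Conditions: second-generation Grubbs catalyst RuCl2(=CHPh)(H2IMes)(PCy3) (3 mol%), 7 (large excess)/CH2Cl2, rt → 35 °C
Reagents that add atoms: 2-methylbut-2-ene (compound 7), CC=C(C)C
Why: Olefin cross-metathesis of the terminal alkene with excess 7 exchanges =CH2 for =C(CH3)2 with loss of propene; the trisubstituted product is a poor substrate for further metathesis, and the furan and silyl ether are tolerated.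

Step 5
Reactants: 2 2-bromo-1,4-bis(methoxymethoxy)benzene; 8 tert-butyl{[(1R)-1-(furan-3-yl)-4-methylpent-3-en-1-yl]oxy}dimethylsilane
Product: 11 tert-butyl({(1R)-1-[5,8-bis(methoxymethoxy)-1,4-dihydro-1,4-epoxynaphthalen-2-yl]-4-methylpent-3-en-1-yl}oxy)dimethylsilane (two bridgehead diastereomers), via aryllithium 9 (not isolated), via aryne 10 (not isolated)
Conditions: 8 (1 equiv), 2 (2 equiv), LiN(iPr)2 (2.1 equiv, added slowly), THF, −78 °C → rt
Reagents that add atoms: none
Why: LiN(iPr)2 removes the C3 proton of 2, the one flanked by bromine and an OCH2OCH3 group, to give aryllithium 9, which loses LiBr on warming to aryne 10; the strained triple bond then adds to C2 and C5 of the furan ring of 8 in a concerted [4+2] cycloaddition, the established way in which 3,6-dialkoxybenzynes are trapped by furans. Ring A (C1–C4, C4a, C8a) is closed by this intermolecular cycloaddition, which forms C1–C8a and C4–C4a in one operation and leaves the former furan oxygen as the 1,4-bridge. The bridgeheads C1 and C4 become stereocentres that are tied to each other by the bridge but not controlled by the remote C1′ centre, so 11 should form as two diastereomers; this is harmless because both bridgeheads become sp2 in step 6, while C1′ lies outside the reacting atoms and keeps its R configuration. No regioselectivity is required, because the two aryne carbons of 10 are flanked by identical OCH2OCH3 groups and either orientation of the unsymmetrical furan gives the same adduct. The selectivity that is needed is chemoselectivity for the furan over addition of amine to 10, ene reaction at the side-chain alkene and metalation or O-arylation of 8; it is secured by lithiating at −78 °C before the aryne is released on warming, by the excess of 2 and base over the furan, by the silyl cap on the carbinol oxygen and by the inability of LiN(iPr)2 to lithiate the furan at that temperature.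

Step 6
Reactants: 11 tert-butyl({(1R)-1-[5,8-bis(methoxymethoxy)-1,4-dihydro-1,4-epoxynaphthalen-2-yl]-4-methylpent-3-en-1-yl}oxy)dimethylsilane
Product: 14 2-[(1R)-1-{[tert-butyl(dimethyl)silyl]oxy}-4-methylpent-3-en-1-yl]-5,8-bis(methoxymethoxy)naphthalene-1,4-dione, via ortho-substituted naphthol 12 (not isolated), via meta-substituted naphthol 13 (not isolated)
Conditions: CSA (10 mol%), CH2Cl2, 0 °C; then, in the same flask, Na2HPO4/KH2PO4 buffer (aq, pH 7), (KSO3)2NO (3 equiv), Bu4NHSO4 (cat.), rt
Reagents that add atoms: potassium nitrosodisulfonate (Fremy's salt), [K+].[K+].[O]N(S(=O)(=O)[O-])S(=O)(=O)[O-]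
Why: Acid-catalysed isomerisation of the 1,4-epoxy-1,4-dihydronaphthalene (protonation of the bridge oxygen, ionisation of a bridge C–O bond to a benzylic, allylic cation stabilised by the ortho acetal oxygen, then 1,2-hydride shift and enolisation) should give naphthol 12 through the cation that places charge on the substituted carbon C2 and some 13 through the other ionisation, and Teuber oxidation of the buffered crude mixture (hydrogen abstraction from the phenol by one nitrosodisulfonate radical, O-coupling of a second at the free para carbon C4, loss of imidodisulfonate) should bring both naphthols to the same 2-substituted para-quinone while the silyl ether, the aryl acetals, the alkene and C1′ are left alone.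

Step 7
Reactants: 14 2-[(1R)-1-{[tert-butyl(dimethyl)silyl]oxy}-4-methylpent-3-en-1-yl]-5,8-bis(methoxymethoxy)naphthalene-1,4-dione
Product: 15 2-[(1R)-1-hydroxy-4-methylpent-3-en-1-yl]-5,8-bis(methoxymethoxy)naphthalene-1,4-dione
Conditions: HF·pyridine, pyridine, THF, 0 °C → rt
Reagents that add atoms: none
Why: Fluoride-mediated desilylation under buffered, weakly acidic conditions cleaves only the Si–O bond, so configuration at C1′ is retained, and it spares the base-sensitive quinone, the aryl methoxymethyl ethers and the alkene.

Step 8
Reactants: 15 2-[(1R)-1-hydroxy-4-methylpent-3-en-1-yl]-5,8-bis(methoxymethoxy)naphthalene-1,4-dione; 16 3-methylbut-2-enoic acid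
Product: 18 (1R)-1-[5,8-bis(methoxymethoxy)-1,4-dioxo-1,4-dihydronaphthalen-2-yl]-4-methylpent-3-en-1-yl 3-methylbut-2-enoate, via O-acylisourea 17 (not isolated)
Conditions: DCC, DMAP (cat.), CH2Cl2, 0 °C → rt
Reagents that add atoms: 3-methylbut-2-enoic acid (compound 16), CC(C)=CC(O)=O
Why: Steglich esterification, in which the acid is activated as O-acylisourea 17 and passed by DMAP to the only free hydroxyl of 15 with retention at C1′ (acyl–oxygen bond formation), the phenols being masked and the mild conditions keeping the acyl double bond in conjugation.

Step 9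
Reactants: 18 (1R)-1-[5,8-bis(methoxymethoxy)-1,4-dioxo-1,4-dihydronaphthalen-2-yl]-4-methylpent-3-en-1-yl 3-methylbut-2-enoate
Product: 19 (1R)-1-(5,8-dihydroxy-1,4-dioxo-1,4-dihydronaphthalen-2-yl)-4-methylpent-3-en-1-yl 3-methylbut-2-enoate
Conditions: HCl (2 M aq)/THF (1:4), rt
Reagents that add atoms: none
Why: Acid-catalysed acetal hydrolysis of the two aryl methoxymethyl ethers, which sit peri to the quinone carbonyls and release good phenol leaving groups, should give the doubly chelated naphthazarin in dilute acid at room temperature, conditions under which the secondary unsaturated ester, the trisubstituted alkene and the C1′ configuration should persist.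

**Compound list**

1 | 2-bromobenzene-1,4-diol | Oc1ccc(O)c(Br)c1 | starting material
2 | 2-bromo-1,4-bis(methoxymethoxy)benzene | COCOc1ccc(OCOC)c(Br)c1 | intermediate
3 | furan-3-carbaldehyde | O=Cc1ccoc1 | starting material
4 | (1R)-1-(furan-3-yl)but-3-en-1-yl bis(isopinocampheyl)borinate, (−)-α-pinene series | C=CC[C@@H](OB([C@H]1C[C@H]2C[C@@H]([C@@H]1C)C2(C)C)[C@H]1C[C@H]2C[C@@H]([C@@H]1C)C2(C)C)c1ccoc1 | intermediate (not isolated)
5 | (1R)-1-(furan-3-yl)but-3-en-1-ol | C=CC[C@@H](O)c1ccoc1 | intermediate
6 | tert-butyl{[(1R)-1-(furan-3-yl)but-3-en-1-yl]oxy}dimethylsilane | C=CC[C@@H](O[Si](C)(C)C(C)(C)C)c1ccoc1 | intermediate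
7 | 2-methylbut-2-ene | CC=C(C)C | starting material
8 | tert-butyl{[(1R)-1-(furan-3-yl)-4-methylpent-3-en-1-yl]oxy}dimethylsilane | CC(C)=CC[C@@H](O[Si](C)(C)C(C)(C)C)c1ccoc1 | intermediate
9 | [2-bromo-3,6-bis(methoxymethoxy)phenyl]lithium | [Li]c1c(Br)c(OCOC)ccc1OCOC | intermediate (not isolated)
10 | 3,6-bis(methoxymethoxy)benzyne | COCOC1=CC=C(OCOC)C#C1 | intermediate (not isolated)
11 | tert-butyl({(1R)-1-[5,8-bis(methoxymethoxy)-1,4-dihydro-1,4-epoxynaphthalen-2-yl]-4-methylpent-3-en-1-yl}oxy)dimethylsilane, both bridgehead diastereomers | CC(C)=CC[C@@H](O[Si](C)(C)C(C)(C)C)C1=CC2OC1c1c(OCOC)ccc(OCOC)c12 | intermediate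
12 | 2-[(1R)-1-{[tert-butyl(dimethyl)silyl]oxy}-4-methylpent-3-en-1-yl]-5,8-bis(methoxymethoxy)naphthalen-1-ol | CC(C)=CC[C@@H](O[Si](C)(C)C(C)(C)C)c1ccc2c(OCOC)ccc(OCOC)c2c1O | intermediate (not isolated)
13 | 3-[(1R)-1-{[tert-butyl(dimethyl)silyl]oxy}-4-methylpent-3-en-1-yl]-5,8-bis(methoxymethoxy)naphthalen-1-ol | CC(C)=CC[C@@H](O[Si](C)(C)C(C)(C)C)c1cc(O)c2c(OCOC)ccc(OCOC)c2c1 | intermediate (not isolated)
14 | 2-[(1R)-1-{[tert-butyl(dimethyl)silyl]oxy}-4-methylpent-3-en-1-yl]-5,8-bis(methoxymethoxy)naphthalene-1,4-dione | CC(C)=CC[C@@H](O[Si](C)(C)C(C)(C)C)C1=CC(=O)c2c(OCOC)ccc(OCOC)c2C1=O | intermediate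
15 | 2-[(1R)-1-hydroxy-4-methylpent-3-en-1-yl]-5,8-bis(methoxymethoxy)naphthalene-1,4-dione | CC(C)=CC[C@@H](O)C1=CC(=O)c2c(OCOC)ccc(OCOC)c2C1=O | intermediate
16 | 3-methylbut-2-enoic acid | CC(C)=CC(O)=O | starting material
17 | N,N′-dicyclohexyl-O-(3-methylbut-2-enoyl)isourea | CC(C)=CC(=O)OC(=NC1CCCCC1)NC1CCCCC1 | intermediate (not isolated)
18 | (1R)-1-[5,8-bis(methoxymethoxy)-1,4-dioxo-1,4-dihydronaphthalen-2-yl]-4-methylpent-3-en-1-yl 3-methylbut-2-enoate | CC(C)=CC[C@@H](OC(=O)C=C(C)C)C1=CC(=O)c2c(OCOC)ccc(OCOC)c2C1=O | intermediate
19 | (1R)-1-(5,8-dihydroxy-1,4-dioxo-1,4-dihydronaphthalen-2-yl)-4-methylpent-3-en-1-yl 3-methylbut-2-enoate | CC(C)=CC[C@@H](OC(=O)C=C(C)C)C1=CC(=O)c2c(O)ccc(O)c2C1=O | target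

**Step count**

Total: 9 steps. Longest linear sequence: 8 steps (steps 2 to 9, from furan-3-carbaldehyde).

**Steps most likely to fail**

Step 5. With the furan as the limiting partner, the aryne may be consumed by addition of diisopropylamine, by ene reaction at the side-chain alkene or by self-reaction faster than by cycloaddition, so that conversion of 8 stalls. The fallback sets out from 2 and comes back at 11, and it generates the aryne by halogen–metal exchange instead of deprotonation. Compound 2 is lithiated with LiN(iPr)2 in THF at −78 °C, where aryllithium 9 persists, and quenched with I2 to give 2-bromo-3-iodo-1,4-bis(methoxymethoxy)benzene F1. F1 and 8 in toluene/THF are then treated with n-BuLi at −78 °C; iodine–lithium exchange, far faster than any lithiation of the furan, regenerates 9 in an amine-free medium, and warming releases 10 for the same cycloaddition to 11.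

Step 6. Under the acid a methoxymethyl group may be lost or transferred to the new peri naphthol oxygen, or the silyloxy group at C1′ may ionise once an ortho hydroxyl is present. In the oxidation, the meta-substituted naphthol 13, whose para carbon is flanked by the side chain and a peri acetal, may be oxidised at the ortho carbon instead. The fallback sets out from 11 and comes back at 14, and it replaces the one-flask protonation and radical oxidation by two separate operations of different mechanism. The monovalent rhodium complex [Rh(CO)2Cl]2 (2–5 mol%) in CHCl3 at room temperature inserts into the strained allylic bridge C–O bond and isomerises the oxabicycle to naphthols 12 and 13 under neutral conditions. The isolated naphthols are then oxidised with PhI(OAc)2 (2.2 equiv) in MeCN/H2O at 0 °C, an ionic two-electron phenol oxidation in which water delivers the para oxygen, to give 14. This fallback makes no new compound (F0).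

Step 9. The acid needed to cleave both acetals may also solvolyse the C1′ ester (ionisation is helped by the hydroquinone tautomer of the product) or add across the trisubstituted alkene. The fallback sets out from 15 and comes back at 19, and it inverts the order of deprotection and acylation so that the ester never meets acid. Compound 15 is hydrolysed with cold dilute aqueous HCl in THF to shikonin, 5,8-dihydroxy-2-[(1R)-1-hydroxy-4-methylpent-3-en-1-yl]naphthalene-1,4-dione F2, a known natural product against which the material can be checked. Steglich acylation with 16 (DCC, catalytic DMAP, CH2Cl2, 0 °C, through 17) should then esterify only the side-chain hydroxyl, because the two peri hydroxyls are locked in hydrogen bonds to the quinone carbonyls, and give 19.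

**Further compounds**

F1 | step 5 | 2-bromo-3-iodo-1,4-bis(methoxymethoxy)benzene | COCOc1ccc(OCOC)c(I)c1Br
F0 | step 6 | none | none
F2 | step 9 | 5,8-dihydroxy-2-[(1R)-1-hydroxy-4-methylpent-3-en-1-yl]naphthalene-1,4-dione (shikonin) | CC(C)=CC[C@@H](O)C1=CC(=O)c2c(O)ccc(O)c2C1=O
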